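## Analysis of the target

Bisabolane numbering is used throughout: ring C1–C6 (C1 ester carbinol, C2 ketone, C3 quaternary oxirane carbon with methyl C15, C4 oxirane CH, C5 methylene, C6 methine) and chain C7(=C14H2)–C8–C9–C10–C11(C12)(C13) attached at C6.

- The target is a cyclohexanone ring C1–C6 with an oxirane C3–O–C4 and an angelate at C1. At C6 it carries the chain C7(=C14H2)–C8H(OAng)–C9H2–C10H(OH)–C11(OH)Me2.
- It has six stereocentres: 1S,3R,4R,6R in the ring and 8S,10S in the chain. C8 and C10 form an anti-1,3-diol mono-ester.
- On the ring, the oxirane oxygen, the C1–O bond and the C6–C7 bond all lie on one face; C15, H1, H4 and H6 lie on the other.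
- C1–C8, C14 and C15 are the ten carbons of (S)-carvone: its carbonyl is C2, its enone alkene is C3=C4, its isopropenyl group is C7/C14/C8, and its stereocentre is C6.
- Sensitive groups:
  - two angelates, which isomerise Z to E on acyl activation;
  - the C1 α-acyloxy ketone, which is epimerisable and probably the less stable epimer;
  - the α,β-epoxy ketone;
  - the allylic ester at C8, next to a free diol.
- The skeleton is not the difficulty. The difficulty is that all three ring C–O bonds sit on the face shielded by the C6 substituent, whereas peroxide conjugate addition and enolate oxidation on a carvone ring both deliver oxygen anti to it.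
- The move this structure invites is therefore: buy C6 with the whole C10 unit and build nothing of the ring. C6 is relayed through a sacrificial C2 carbinol that delivers the oxirane oxygen intramolecularly to C3/C4. The other two contra-steric or labile C–O bonds (C1–O and C8–O) are formed by SN2 with the angelate as nucleophile.

## Retrosynthetic reasoning

**19 to 17 (C10–O and C11–O).** The diol is introduced last by ligand-controlled osmylation of the prenyl alkene of 17. This is the only point where free hydroxyls coexist with the esters, so no protecting group is needed. The C10=C11 alkene is the only electron-rich trisubstituted alkene in 17.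

**17 to 15 + 8 (C8–O, not the acyl C–O).** The C8 ester bond is cut between C8 and oxygen. Forward, angelic acid 8 displaces an activated 8R hydroxyl with inversion. The acid is never activated as an acyl donor, so the Z geometry is safe, and the conditions are neutral, so the C1 centre is safe.

**15 to 14 to 12 (C10=C11, then C8–C9).** The prenyl terminus comes from cross-metathesis of the allyl group of 14. The C8–C9 bond, the only C–C bond between building blocks, comes from reagent-controlled allylboration of aldehyde 12. The skeleton is cut here because C8 is the former isopropenyl methyl of carvone and can be raised to the aldehyde level without touching C6.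

**12 to 10 (C8 oxidation level).** The aldehyde is unmasked from an allylic chloride that is installed in the first step. The chloride survives the hydride, enolate and Mitsunobu steps that an aldehyde would not.

**10 to 7 + 8 (C1–O).** The cis C1 angelate arises by SN2 inversion of the trans α-hydroxy ketone 7 with 8. Enolate oxidation can only give the trans alcohol, so inversion converts the easy configuration into the required one and installs the ester in the same step.

**7 to 5 (C1–O of the alcohol).** Hydroxylation of the enolate of 5. C1 is the only enolisable position because C3 is quaternary.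

**5 to 4 to 3 (oxirane, C3 and C4).** A Weitz–Scheffer epoxidation of the enone would add anti to the C6 substituent. The enone is therefore reduced to the cis allylic alcohol 3, whose C2 oxygen carries the oxidant to the syn face to give 4. The C2 stereocentre is then erased by oxidation to 5.

**3 to 2 to 1.** 1,2-Reduction of chloro-enone 2, which comes from ene-type chlorination of (S)-carvone 1.

## Alternatives that were turned down

**Alternative 1: (the textbook route)** Same carvone skeleton, but the oxirane is made by forming C4–O through conjugate addition of hydroperoxide to enone 2 and closing C3–O (Weitz–Scheffer), followed by enolate oxidation and O-acylation with an activated angelic acid.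
- Forward key step: alkaline peroxide epoxidation of 2 to A1.
- Reason turned down: the hydroperoxide adds axially at C4 anti to the C6 substituent, so A1 carries the oxirane trans to the side chain. Enolate oxidation then gives A2 with all ring oxygens on the wrong face. C6 has no acidifying neighbour and cannot be epimerised, so the error is permanent. The route is two steps shorter but reaches a diastereomer of the target.

**Alternative 2:** Build the ring by Diels–Alder reaction (the classical bisabolane construction), forming C4–C5 and C6–C1 from diene A3 and the α'-hydroxy vinyl ketone A4, whose C8 carbinol controls the face through the internal hydrogen bond.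
- Forward key step: endo cycloaddition to A5 with C1–O and C6–C7 cis.
- Reason turned down: it assembles a ring that 1 supplies with C6 already set. A5 still needs oxidation at C2 (in competition with the other allylic position), the same contra-steric oxirane relay and a C7 methylenation. A4 alone costs at least five steps, so the total would be near twenty.

**Alternative 3:** Take both ring oxygens from one molecule of O2: [4+2] addition of singlet oxygen across C1 and C4 of the silyl dienol ether A6 to endoperoxide A7, then O–O cleavage and rearrangement to the silyloxy epoxy ketone A8.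
- Forward key step: the photooxygenation.
- Reason turned down: singlet oxygen approaches a 5-substituted cyclohexa-1,3-diene anti to the substituent, and no hydrogen-bond donor is within reach to override this. A7 and A8 would therefore carry both oxygens trans to the side chain, the one relationship that cannot be repaired. The homolytic rearrangement also competes with ene and dioxetane pathways of the enol ether.

Key step: step 3

Assumption: the target is taken exactly as the SMILES defines it, (1S,3R,4R,6R,8S,10S) with the oxirane oxygen, the C1 oxygen and the C6–C7 bond on the same ring face.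

## Route

Step 1
Reactants: 1 (S)-(+)-carvone
Product: 2 (5S)-5-(3-chloroprop-1-en-2-yl)-2-methylcyclohex-2-en-1-one (10-chlorocarvone)
Conditions: Ca(OCl)2, CO2 (s), CH2Cl2/H2O, 0 °C
Reagents that add atoms: calcium hypochlorite, [Ca+2].[O-]Cl.[O-]Cl
Why: Ene-type allylic chlorination by HOCl formed in situ; only the electron-rich 1,1-disubstituted alkene reacts, the enone alkene is inert. The chlorinated carbon becomes C8, the former methyl becomes C14, and C6 is untouched.

Step 2
Reactants: 2 10-chlorocarvone
Product: 3 (1S,5S)-5-(3-chloroprop-1-en-2-yl)-2-methylcyclohex-2-en-1-ol (chloro-cis-carveol)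
Conditions: NaBH4, CeCl3·7H2O, MeOH, −78 to −20 °C
Reagents that add atoms: none
Why: Luche 1,2-reduction; axial hydride delivery should give the alcohol cis to the C6 substituent (temporary stereocentre at C2, controlled by C6). The allylic chloride is inert to borohydride at this temperature.

Step 3
Reactants: 3 chloro-cis-carveol
Product: 4 (1S,2S,4R,6R)-4-(3-chloroprop-1-en-2-yl)-1-methyl-7-oxabicyclo[4.1.0]heptan-2-ol (hydroxyl, oxirane and side chain all cis)
Conditions: VO(acac)2 (3 mol %), t-BuOOH (1.3 equiv, decane), CH2Cl2, 0 °C to rt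
Reagents that add atoms: tert-butyl hydroperoxide, CC(C)(C)OO
Why: Vanadium-catalysed hydroxyl-directed epoxidation (Sharpless–Michaelson type), for which cyclic allylic alcohols including the parent cis-carveol are the closest precedent. The C2 hydroxyl exchanges onto oxovanadium(V), which also binds the alkyl peroxide, and the peroxide oxygen is transferred within this complex to the adjacent C3=C4 alkene. The oxirane is closed by a concerted, suprafacial oxygen-atom transfer in which both C–O bonds form on the same alkene face. C3 and C4 are set together by the C2 carbinol, which itself was set by C6 in step 2, so the oxygen arrives syn to the C6 substituent, the face that reagent approach alone avoids. The step needs face selectivity (secured by the metal–alkoxide tether) and site selectivity over C7=C14. That alkene is only bishomoallylic to the hydroxyl and is deactivated by the allylic chlorine, so the allylic alkene should react far faster. Low temperature and slow peroxide addition should limit dehydrogenation of the allylic alcohol back to 2.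

Step 4
Reactants: 4 cis-epoxy alcohol
Product: 5 (1R,4S,6R)-4-(3-chloroprop-1-en-2-yl)-1-methyl-7-oxabicyclo[4.1.0]heptan-2-one
Conditions: Dess–Martin periodinane, CH2Cl2, 0 °C to rt
Reagents that add atoms: none
Why: Dess–Martin oxidation under near-neutral conditions removes the temporary C2 stereocentre and restores the ketone without opening the oxirane or displacing the chloride.

Step 5
Reactants: 5 cis-epoxy ketone
Product: 7 (1R,3R,4R,6R)-4-(3-chloroprop-1-en-2-yl)-3-hydroxy-1-methyl-7-oxabicyclo[4.1.0]heptan-2-one (hydroxyl trans to the side chain), via potassium enolate 6 (not isolated)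
Conditions: KHMDS (1.05 equiv), THF, −78 °C; then (±)-trans-2-(phenylsulfonyl)-3-phenyloxaziridine, −78 °C; AcOH quench
Reagents that add atoms: trans-2-(phenylsulfonyl)-3-phenyloxaziridine, O=S(=O)(N1OC1c1ccccc1)c1ccccc1
Why: Davis oxidation of the only possible enolate (C3 is quaternary). The oxaziridine should attack C1 anti to the adjacent C6 substituent and give the trans alcohol; the enolate oxygen is geometrically unable to reach the allylic chloride.

Step 6
Reactants: 7 trans-α-hydroxy ketone; 8 angelic acid
Product: 10 (1R,3S,4R,6R)-4-(3-chloroprop-1-en-2-yl)-1-methyl-2-oxo-7-oxabicyclo[4.1.0]heptan-3-yl (Z)-2-methylbut-2-enoate (ester cis to the side chain), via alkoxyphosphonium angelate 9 (not isolated)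
Conditions: PPh3, DIAD, toluene, 0 °C to rt
Reagents that add atoms: none
Why: Mitsunobu esterification; SN2 at the carbonyl-activated C1 inverts the centre to the required 1S (cis) configuration. Because 8 reacts as a carboxylate and is never acyl-activated, the Z double bond should not isomerise.

Step 7
Reactants: 10 C1 angelate chloride
Product: 12 (1R,3S,4R,6R)-1-methyl-2-oxo-4-(3-oxoprop-1-en-2-yl)-7-oxabicyclo[4.1.0]heptan-3-yl (Z)-2-methylbut-2-enoate, via N-alkoxymorpholinium chloride 11 (not isolated)
Conditions: NMO (4 equiv), KI (0.2 equiv), NaHCO3, 4 Å MS, MeCN, 40 °C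
Reagents that add atoms: N-methylmorpholine N-oxide, C[N+]1([O-])CCOCC1
Why: Amine N-oxide (Ganem/Kornblum-type) oxidation of an allylic halide: SN2 displacement by the N-oxide oxygen, then loss of the amine, gives the enal. The only bases present are weak (N-methylmorpholine, bicarbonate), which should spare the C1 stereocentre.

Step 8
Reactants: 12 enal
Product: 14 (1R,3S,4R,6R)-4-[(3R)-3-hydroxyhexa-1,5-dien-2-yl]-1-methyl-2-oxo-7-oxabicyclo[4.1.0]heptan-3-yl (Z)-2-methylbut-2-enoate, via diisopinocampheylborinate 13 (not isolated)
Conditions: (+)-Ipc2B(allyl) (from (−)-α-pinene), Et2O, −78 °C; then pH 7 buffer, MeOH, H2O2, 0 °C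
Reagents that add atoms: (+)-B-allyldiisopinocampheylborane, C=CCB(C1CC2CC(C1C)C2(C)C)C1CC2CC(C1C)C2(C)C
Why: Brown asymmetric allylboration through a chair transition state; the (+)-reagent should add to the Re face of the aldehyde and give 8R. The aldehyde reacts at −78 °C, where the hindered ring ketone does not.

Step 9
Reactants: 14 (8R)-homoallylic alcohol
Product: 15 (1R,3S,4R,6R)-4-[(3R)-3-hydroxy-6-methylhepta-1,5-dien-2-yl]-1-methyl-2-oxo-7-oxabicyclo[4.1.0]heptan-3-yl (Z)-2-methylbut-2-enoate
Conditions: 2-methyl-2-butene (excess), Grubbs II (5 mol %), 1,4-benzoquinone (10 mol %), CH2Cl2, 40 °C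
Reagents that add atoms: 2-methyl-2-butene, CC=C(C)C
Why: Olefin cross-metathesis; only the monosubstituted alkene is reactive, while C7=C14 and the angelate alkene are too hindered or electron-poor. The step is placed before the C8 ester so that ring-closing metathesis onto a C8 angelate cannot compete.

Step 10
Reactants: 15 (8R)-prenyl alcohol; 8 angelic acid
Product: 17 (1R,3S,4R,6R)-1-methyl-4-[(3S)-6-methyl-3-{[(Z)-2-methylbut-2-enoyl]oxy}hepta-1,5-dien-2-yl]-2-oxo-7-oxabicyclo[4.1.0]heptan-3-yl (Z)-2-methylbut-2-enoate, via alkoxyphosphonium angelate 16 (not isolated)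
Conditions: PPh3, DIAD, toluene, 0 °C to rt
Reagents that add atoms: none
Why: Second Mitsunobu esterification; direct SN2 at the allylic C8 inverts 8R to 8S. It is again base-free, so the C1 α-acyloxy ketone and both Z esters should be preserved.

Step 11
Reactants: 17 bis-angelate
Product: 19 target, (1S,3R,4R,6R,8S,10S)-1,8-bis(angeloyloxy)-3,4-epoxy-10,11-dihydroxybisabol-7(14)-en-2-one, via osmate ester 18 (not isolated)
Conditions: OsO4 (1.05 equiv), (DHQ)2PHAL (1.1 equiv), toluene, −78 °C; then aq. NaHSO3, THF, rt
Reagents that add atoms: osmium tetroxide, O=[Os](=O)(=O)=O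
Why: Ligand-accelerated Sharpless-type osmylation of the only electron-rich trisubstituted alkene; the DHQ ligand should direct attack to the face that gives 10S. Stoichiometric, carbonate-free conditions are chosen so that the epimerisable C1 centre never meets aqueous base.

## Compound list

1 | (S)-(+)-carvone, (5S)-2-methyl-5-(prop-1-en-2-yl)cyclohex-2-en-1-one | C=C(C)[C@H]1CC=C(C)C(=O)C1 | starting material
2 | (5S)-5-(3-chloroprop-1-en-2-yl)-2-methylcyclohex-2-en-1-one | C=C(CCl)[C@H]1CC=C(C)C(=O)C1 | intermediate
3 | (1S,5S)-5-(3-chloroprop-1-en-2-yl)-2-methylcyclohex-2-en-1-ol | C=C(CCl)[C@H]1CC=C(C)[C@@H](O)C1 | intermediate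
4 | (1S,2S,4R,6R)-4-(3-chloroprop-1-en-2-yl)-1-methyl-7-oxabicyclo[4.1.0]heptan-2-ol | C=C(CCl)[C@H]1C[C@H]2O[C@@]2(C)[C@@H](O)C1 | intermediate
5 | (1R,4S,6R)-4-(3-chloroprop-1-en-2-yl)-1-methyl-7-oxabicyclo[4.1.0]heptan-2-one | C=C(CCl)[C@H]1C[C@H]2O[C@@]2(C)C(=O)C1 | intermediate
6 | potassium enolate of 5 | C=C(CCl)[C@H]1C[C@H]2O[C@@]2(C)C([O-])=C1.[K+] | intermediate
7 | (1R,3R,4R,6R)-4-(3-chloroprop-1-en-2-yl)-3-hydroxy-1-methyl-7-oxabicyclo[4.1.0]heptan-2-one | C=C(CCl)[C@H]1C[C@H]2O[C@@]2(C)C(=O)[C@@H]1O | intermediate
8 | angelic acid, (Z)-2-methylbut-2-enoic acid | C/C=C(/C)C(=O)O | starting material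
9 | alkoxytriphenylphosphonium angelate derived from 7 | C=C(CCl)[C@H]1C[C@H]2O[C@@]2(C)C(=O)[C@@H]1O[P+](c1ccccc1)(c1ccccc1)c1ccccc1.C/C=C(/C)C(=O)[O-] | intermediate
10 | (1R,3S,4R,6R)-4-(3-chloroprop-1-en-2-yl)-1-methyl-2-oxo-7-oxabicyclo[4.1.0]heptan-3-yl (Z)-2-methylbut-2-enoate | C=C(CCl)[C@H]1C[C@H]2O[C@@]2(C)C(=O)[C@H]1OC(=O)/C(C)=C\C | intermediate
11 | N-alkoxy-N-methylmorpholinium chloride derived from 10 | C=C(CO[N+]1(C)CCOCC1)[C@H]1C[C@H]2O[C@@]2(C)C(=O)[C@H]1OC(=O)/C(C)=C\C.[Cl-] | intermediate
12 | (1R,3S,4R,6R)-1-methyl-2-oxo-4-(3-oxoprop-1-en-2-yl)-7-oxabicyclo[4.1.0]heptan-3-yl (Z)-2-methylbut-2-enoate | O=CC(=C)[C@H]1C[C@H]2O[C@@]2(C)C(=O)[C@H]1OC(=O)/C(C)=C\C | intermediate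
13 | diisopinocampheylborinate of 14 (Ipc groups from (−)-α-pinene, drawn without configuration) | C=C([C@@H](CC=C)OB(C1CC2CC(C1C)C2(C)C)C1CC2CC(C1C)C2(C)C)[C@H]1C[C@H]2O[C@@]2(C)C(=O)[C@H]1OC(=O)/C(C)=C\C | intermediate
14 | (1R,3S,4R,6R)-4-[(3R)-3-hydroxyhexa-1,5-dien-2-yl]-1-methyl-2-oxo-7-oxabicyclo[4.1.0]heptan-3-yl (Z)-2-methylbut-2-enoate | C=C([C@H](O)CC=C)[C@H]1C[C@H]2O[C@@]2(C)C(=O)[C@H]1OC(=O)/C(C)=C\C | intermediate
15 | (1R,3S,4R,6R)-4-[(3R)-3-hydroxy-6-methylhepta-1,5-dien-2-yl]-1-methyl-2-oxo-7-oxabicyclo[4.1.0]heptan-3-yl (Z)-2-methylbut-2-enoate | C=C([C@H](O)CC=C(C)C)[C@H]1C[C@H]2O[C@@]2(C)C(=O)[C@H]1OC(=O)/C(C)=C\C | intermediate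
16 | alkoxytriphenylphosphonium angelate derived from 15 | C=C([C@@H](CC=C(C)C)O[P+](c1ccccc1)(c1ccccc1)c1ccccc1)[C@H]1C[C@H]2O[C@@]2(C)C(=O)[C@H]1OC(=O)/C(C)=C\C.C/C=C(/C)C(=O)[O-] | intermediate
17 | (1R,3S,4R,6R)-1-methyl-4-[(3S)-6-methyl-3-{[(Z)-2-methylbut-2-enoyl]oxy}hepta-1,5-dien-2-yl]-2-oxo-7-oxabicyclo[4.1.0]heptan-3-yl (Z)-2-methylbut-2-enoate | C=C([C@H](CC=C(C)C)OC(=O)/C(C)=C\C)[C@H]1C[C@H]2O[C@@]2(C)C(=O)[C@H]1OC(=O)/C(C)=C\C | intermediate
18 | cyclic osmate(VI) ester of 19 (alkaloid ligand on osmium not drawn) | C=C([C@H](C[C@@H]3O[Os](=O)(=O)OC3(C)C)OC(=O)/C(C)=C\C)[C@H]1C[C@H]2O[C@@]2(C)C(=O)[C@H]1OC(=O)/C(C)=C\C | intermediate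
19 | (1R,3S,4R,6R)-4-[(3S,5S)-5,6-dihydroxy-6-methyl-3-{[(Z)-2-methylbut-2-enoyl]oxy}hept-1-en-2-yl]-1-methyl-2-oxo-7-oxabicyclo[4.1.0]heptan-3-yl (Z)-2-methylbut-2-enoate | C=C([C@H](C[C@H](O)C(C)(C)O)OC(=O)/C(C)=C\C)[C@H]1C[C@H]2O[C@@]2(C)C(=O)[C@H]1OC(=O)/C(C)=C\C | target

## Step count and least certain steps

Total: 11 steps. Longest linear sequence: 11 steps from 1. No protecting group is used.

**Step 3 (key step).**
- What may go wrong: vanadium-mediated dehydrogenation of the allylic alcohol back to the enone, which competes because the hydroxyl is pseudo-equatorial in the preferred half-chair of 3. The resulting slow oxygen transfer also lets undirected background epoxidation erode the syn selectivity.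
- Fallback, from 3 back to 4: the oxygen is delivered by a tethered carbonate instead of a metal alkoxide. Compound 3 is converted into its tert-butyl carbonate F1 (NaHMDS, Boc2O). Iodine monobromide at −80 °C closes the cis-fused iodo cyclic carbonate F2, in which the carbonate oxygen has attacked C3 and iodine sits anti at C4. Potassium carbonate in methanol then cleaves the carbonate, and the C3 alkoxide displaces iodide to give 4.

**Step 5.**
- What may go wrong: incomplete facial discrimination in the oxygen transfer, since the C3 methyl lies on the face anti to the C6 substituent, and addition of the enolate to the sulfonimine by-product.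
- Fallback, from 5 back to 7: a neutral Rubottom sequence. Soft enolisation (TMSOTf, Et3N) gives the trimethylsilyl enol ether F3. Its enol ether double bond is epoxidised with dimethyldioxirane at −78 °C, and mild acidic work-up gives 7.

**Step 6.**
- What may go wrong: the carboxylate has to enter syn to the C6 substituent. The alkoxyphosphonium ion may instead lose its acidic C1 proton, which leads to epimerisation, retention or recovered alcohol.
- Fallback, from 7 back to 10: inversion by C–H rather than C–O bond formation. The dianion of 7 (LDA, 2.2 equiv, −78 °C) is protonated kinetically with 2,6-di-tert-butylphenol on the face anti to the C6 substituent, giving the cis-α-hydroxy ketone F4. This is acylated with retention by the mixed anhydride of 8 and 2,4,6-trichlorobenzoyl chloride (Et3N, toluene) to give 10.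

**Step 10.**
- What may go wrong: SN2' attack at the unhindered C14 terminus, giving the transposed primary allylic ester, or ionisation of the allylic alkoxyphosphonium ion with loss of stereochemical fidelity.
- Fallback, from 12 back to 17: C8 is set directly as 8S and acylated with retention. Allylboration of 12 with (−)-Ipc2B(allyl) gives the (8S)-homoallylic alcohol F5. Cross-metathesis with 2-methyl-2-butene gives the (8S)-prenyl alcohol F6. Acylation with the mixed anhydride of 8 and 2,4,6-trichlorobenzoyl chloride gives 17.

**Step 11.**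
- What may go wrong: insufficient face selectivity at C10, which rests on the ligand alone and may be mismatched with C8, and competing osmylation of C7=C14.
- Fallback, from 12 back to 19: C10 is set by substrate control.
  - Commercial 3-hydroxy-3-methylbutan-2-one is silylated (TESCl, imidazole) to 3-methyl-3-(triethylsilyloxy)butan-2-one F7.
  - Its diisopinocampheylboron enolate is added to 12 to give the (8S)-β-hydroxy ketone F8. The Ipc2BCl antipode that gives 8S has to be confirmed on a model aldehyde; its sense was not fixed here.
  - Hydroxyl-directed reduction with Me4NBH(OAc)3 gives the 8,10-anti diol F9.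
  - The less hindered C8 hydroxyl is acylated with the mixed anhydride of 8 to give the C11 silyl ether F10.
  - HF·pyridine liberates 19.

## Further compounds

F1 | step 3 | tert-butyl (1S,5S)-5-(3-chloroprop-1-en-2-yl)-2-methylcyclohex-2-en-1-yl carbonate | C=C(CCl)[C@H]1CC=C(C)[C@@H](OC(=O)OC(C)(C)C)C1
F2 | step 3 | cis-fused cyclic carbonate across O2/O3 with iodine at C4 trans to the C3 oxygen | C=C(CCl)[C@H]1C[C@H](I)[C@@]2(C)OC(=O)O[C@H]2C1
F3 | step 5 | trimethylsilyl enol ether of 5 | C=C(CCl)[C@H]1C[C@H]2O[C@@]2(C)C(O[Si](C)(C)C)=C1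
F4 | step 6 | (1R,3S,4R,6R)-4-(3-chloroprop-1-en-2-yl)-3-hydroxy-1-methyl-7-oxabicyclo[4.1.0]heptan-2-one (cis-α-hydroxy ketone) | C=C(CCl)[C@H]1C[C@H]2O[C@@]2(C)C(=O)[C@H]1O
F5 | step 10 | (8S)-homoallylic alcohol, C8 epimer of 14 | C=C([C@@H](O)CC=C)[C@H]1C[C@H]2O[C@@]2(C)C(=O)[C@H]1OC(=O)/C(C)=C\C
F6 | step 10 | (8S)-prenyl alcohol, C8 epimer of 15 | C=C([C@@H](O)CC=C(C)C)[C@H]1C[C@H]2O[C@@]2(C)C(=O)[C@H]1OC(=O)/C(C)=C\C
F7 | step 11 | 3-methyl-3-(triethylsilyloxy)butan-2-one | CC(=O)C(C)(C)O[Si](CC)(CC)CC
F8 | step 11 | (8S)-β-hydroxy ketone, C10 ketone with C11 triethylsilyl ether | C=C([C@@H](O)CC(=O)C(C)(C)O[Si](CC)(CC)CC)[C@H]1C[C@H]2O[C@@]2(C)C(=O)[C@H]1OC(=O)/C(C)=C\C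
F9 | step 11 | (8S,10S)-anti diol with C11 triethylsilyl ether | C=C([C@@H](O)C[C@H](O)C(C)(C)O[Si](CC)(CC)CC)[C@H]1C[C@H]2O[C@@]2(C)C(=O)[C@H]1OC(=O)/C(C)=C\C
F10 | step 11 | C11 triethylsilyl ether of 19 | C=C([C@H](C[C@H](O)C(C)(C)O[Si](CC)(CC)CC)OC(=O)/C(C)=C\C)[C@H]1C[C@H]2O[C@@]2(C)C(=O)[C@H]1OC(=O)/C(C)=C\C
A1 | alternative 1 | trans-epoxy ketone, oxirane anti to the side chain | C=C(CCl)[C@H]1C[C@@H]2O[C@]2(C)C(=O)C1
A2 | alternative 1 | all-trans α-hydroxy epoxy ketone | C=C(CCl)[C@H]1C[C@@H]2O[C@]2(C)C(=O)[C@@H]1O
A3 | alternative 2 | (E)-tert-butyldimethyl[(3-methylbuta-1,3-dien-1-yl)oxy]silane | C=C(C)/C=C/O[Si](C)(C)C(C)(C)C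
A4 | alternative 2 | (4S)-4-hydroxy-5-[(4S)-2,2,5,5-tetramethyl-1,3-dioxolan-4-yl]pent-1-en-3-one | C=CC(=O)[C@@H](O)C[C@@H]1OC(C)(C)OC1(C)C
A5 | alternative 2 | endo Diels–Alder adduct, C1 silyloxy cis to C6 acyl, alkene C2=C3 | O=C([C@@H](O)C[C@@H]2OC(C)(C)OC2(C)C)[C@H]1CCC(C)=C[C@H]1O[Si](C)(C)C(C)(C)C
A6 | alternative 3 | kinetic triethylsilyl dienol ether of 2 | C=C(CCl)[C@H]1CC=C(C)C(O[Si](CC)(CC)CC)=C1
A7 | alternative 3 | 1,4-endoperoxide, peroxide bridge anti to the side chain | C=C(CCl)[C@H]1C[C@@H]2OO[C@H]1C(O[Si](CC)(CC)CC)=C2C
A8 | alternative 3 | all-trans α-silyloxy epoxy ketone | C=C(CCl)[C@H]1C[C@@H]2O[C@]2(C)C(=O)[C@@H]1O[Si](CC)(CC)CC
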